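**Retrosynthetic overview**
1. Ring D (oxepine: 2'-O, CH, CH2, C3, C2, C1', C2') is closed last at the 2'-O–CH bond. The enabling feature: the 2'-oxygen of ring B and the side-chain CH are the ends of a seven-atom chain, and the ArO–CH–C(CH3)2OH unit is an opened prenyl epoxide, so a 2'-phenoxide can open the (S)-epoxide of a 3-prenyl group 7-exo-tet.
2. The precursor is artocarpin triacetate (achiral, no ring D, no carbinol); artocarpin comes from Suzuki–Miyaura coupling of a 6-bromoflavone with an (E)-alkenylboronate.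
3. Ring C (pyranone) comes from cyclodehydration of a C-prenylated 1,3-diketone, itself from a Baker–Venkataraman rearrangement of a ring A ketone esterified with a ring B acid.
4. Ring A regiochemistry comes from the symmetric 4-bromo-3,5-dimethoxyphenol (one possible ortho-acylation product) plus chelation-controlled 5-O-demethylation.
5. Ring order: rings A and B are purchased, ring C forms in step 7, ring D in step 12.

Key step: step 12

Assumption: the L-fructose-derived enantiomer of the Shi ketone (1,2:4,5-di-O-isopropylidene-β-L-erythro-2,3-hexodiulo-2,6-pyranose) is treated as a purchasable catalyst.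

**Route**

Step 1
Reactants: 1 2-bromo-1,3-dimethoxybenzene
Product: 3 4-bromo-3,5-dimethoxyphenol, via arylboronate 2 (not isolated)
Conditions: [Ir(OMe)(cod)]2 (1.5 mol%), dtbpy (3 mol%), B2pin2 (1.0 equiv), THF, 80 °C; evaporate; then Oxone (2KHSO5·KHSO4·K2SO4), acetone–H2O, rt
Reagents that add atoms: Oxone, active component potassium peroxymonosulfate, [K+].[O-]S(=O)(=O)OO (phenol oxygen); bis(pinacolato)diboron, CC1(C)OB(OC1(C)C)B1OC(C)(C)C(C)(C)O1 (boryl group of 2 only)
Why: Sterically governed iridium-catalysed C–H borylation should occur only at C5, the one C–H without an ortho substituent, and oxidation of the boronate then gives the symmetric phenol.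

Step 2
Reactants: 3 4-bromo-3,5-dimethoxyphenol
Product: 4 1-(3-bromo-6-hydroxy-2,4-dimethoxyphenyl)ethan-1-one
Conditions: AcOH, BF3·OEt2 (promoter), 80 °C; aq. NaOAc work-up
Reagents that add atoms: acetic acid, CC(=O)O
Why: BF3-promoted Friedel–Crafts C-acylation ortho to the phenol can give only one regioisomer because the para position carries bromine and the two ortho positions are equivalent.

Step 3
Reactants: 5 methyl 2,4-dihydroxybenzoate
Product: 7 2,4-bis(methoxymethoxy)benzoic acid, via methyl ester 6 (not isolated)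
Conditions: NaH, MOMCl, DMF, 0 °C → rt; then aq. NaOH, MeOH, 60 °C; dilute HCl to pH 4 at 0 °C
Reagents that add atoms: chloromethyl methyl ether, COCCl; sodium hydroxide, [Na+].[OH-] (carboxyl oxygen)
Why: Williamson-type O-alkylation of both phenoxides followed by ester saponification gives a ring B acid whose acetals survive all basic steps and fall off in the acidic step 7.

Step 4
Reactants: 4 1-(3-bromo-6-hydroxy-2,4-dimethoxyphenyl)ethan-1-one; 7 2,4-bis(methoxymethoxy)benzoic acid
Product: 8 2-acetyl-4-bromo-3,5-dimethoxyphenyl 2,4-bis(methoxymethoxy)benzoate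
Conditions: EDC·HCl, DMAP, CH2Cl2, rt
Reagents that add atoms: none
Why: Steglich esterification acylates the only free hydroxyl under neutral conditions that leave the acid-labile acetals intact.

Step 5
Reactants: 8 2-acetyl-4-bromo-3,5-dimethoxyphenyl 2,4-bis(methoxymethoxy)benzoate
Product: 9 1-(3-bromo-6-hydroxy-2,4-dimethoxyphenyl)-3-[2,4-bis(methoxymethoxy)phenyl]propane-1,3-dione
Conditions: KOH, pyridine, 50 °C; AcOH work-up
Reagents that add atoms: none
Why: Baker–Venkataraman rearrangement, in which the methyl ketone enolate takes the aroyl group from the neighbouring ester oxygen and formation of the stabilised diketonate drives the transfer.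

Step 6
Reactants: 9 1-(3-bromo-6-hydroxy-2,4-dimethoxyphenyl)-3-[2,4-bis(methoxymethoxy)phenyl]propane-1,3-dione; 10 1-bromo-3-methylbut-2-ene (prenyl bromide)
Product: 11 1-(3-bromo-6-hydroxy-2,4-dimethoxyphenyl)-3-[2,4-bis(methoxymethoxy)phenyl]-2-(3-methylbut-2-en-1-yl)propane-1,3-dione (racemic)
Conditions: K2CO3, Bu4NI (cat.), acetone, 50 °C
Reagents that add atoms: none
Why: SN2 C-alkylation of the soft diketonate by the allylic bromide should outrun O-alkylation of the chelated phenol; the new stereocentre forms as a racemate and is erased in step 7.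

Step 7
Reactants: 11 the C-prenylated diketone
Product: 13 6-bromo-2-(2,4-dihydroxyphenyl)-5,7-dimethoxy-3-(3-methylbut-2-en-1-yl)-4H-chromen-4-one, via MOM-protected flavone 12 (not isolated)
Conditions: HCl (cat.), MeOH, rt; then 3 M aq. HCl, MeOH, 55 °C
Reagents that add atoms: none
Why: Acid-catalysed cyclodehydration of the o-hydroxyaryl diketone closes ring C at room temperature before the acetals are cleaved, so the ring B 2'-hydroxyl cannot compete for ring closure; warming then removes both acetals by acetal methanolysis.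

Step 8
Reactants: 13 6-bromo-2-(2,4-dihydroxyphenyl)-5,7-dimethoxy-3-(3-methylbut-2-en-1-yl)-4H-chromen-4-one
Product: 14 6-bromo-2-(2,4-dihydroxyphenyl)-5-hydroxy-7-methoxy-3-(3-methylbut-2-en-1-yl)-4H-chromen-4-one
Conditions: MgI2·OEt2 (excess), THF–toluene, 60 °C; aq. NH4Cl work-up
Reagents that add atoms: none
Why: Chelation-controlled ether cleavage, in which magnesium bound between the C4 carbonyl and the 5-methoxy oxygen directs iodide to that methyl group only, under non-protic conditions that should spare the prenyl group and the 7-methoxy group.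

Step 9
Reactants: 15 3-methylbut-1-yne; 16 pinacolborane
Product: 17 (E)-4,4,5,5-tetramethyl-2-(3-methylbut-1-en-1-yl)-1,3,2-dioxaborolane
Conditions: Cp2Zr(H)Cl (5 mol%), Et3N (10 mol%), neat, sealed tube, 60 °C
Reagents that add atoms: none
Why: Zirconium-catalysed hydroboration of a terminal alkyne is a syn, anti-Markovnikov addition and should give the (E)-alkenylboronate only.

Step 10
Reactants: 14 the 6-bromo-5-hydroxyflavone; 17 the (E)-alkenylboronate
Product: 18 artocarpin (2-(2,4-dihydroxyphenyl)-5-hydroxy-7-methoxy-6-[(E)-3-methylbut-1-en-1-yl]-3-(3-methylbut-2-en-1-yl)-4H-chromen-4-one)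
Conditions: Pd(OAc)2 (5 mol%), SPhos (10 mol%), K3PO4, 1,4-dioxane–H2O, 85 °C
Reagents that add atoms: none
Why: Suzuki–Miyaura coupling with retention of alkene geometry, using a bulky electron-rich biarylphosphine for the di-ortho-substituted aryl bromide; free phenols are tolerated.

Step 11
Reactants: 18 artocarpin
Product: 19 artocarpin 5,2',4'-triacetate
Conditions: Ac2O, pyridine, DMAP (cat.), CH2Cl2, rt
Reagents that add atoms: acetic anhydride, CC(=O)OC(C)=O
Why: Nucleophile-catalysed O-acylation masks all three phenols against the oxidant of step 12 and lowers the electron density of ring A and its 6-alkenyl group.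

Step 12
Reactants: 19 artocarpin 5,2',4'-triacetate
Product: 21 target (R)-oxepinoflavone CNP0216454.1, via (S)-epoxide triacetate 20 (not isolated)
Conditions: L-fructose-derived Shi ketone (30 mol%), Oxone (1.3 equiv KHSO5), K2CO3, Bu4NHSO4 (cat.), MeCN–CH2(OMe)2/aq. Na2B4O7 buffer (pH ≈ 10), 0 °C; then aq. Na2S2O3; K2CO3, degassed MeOH, 0 → 40 °C, N2; NH4Cl work-up
Reagents that add atoms: Oxone, active component potassium peroxymonosulfate, [K+].[O-]S(=O)(=O)OO (epoxide oxygen, which ends as the tertiary hydroxyl)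
Why: The dioxirane formed from the L-fructose-derived ketone and KHSO5 transfers oxygen through a spiro transition state to one face of the trisubstituted prenyl alkene to give the (S)-epoxide 20; methanolysis of the acetates then frees the 2'-phenoxide, which opens the epoxide at its secondary carbon by SN2 attack so that the epoxide oxygen becomes the tertiary hydroxyl. The closest known reaction type is Shi epoxidation followed by base-mediated phenoxide opening of a prenyl epoxide, as used for 2-(2-hydroxypropan-2-yl)dihydrobenzofurans and 2-(2-hydroxypropan-2-yl)benzoxepanes. Ring D closes in the 7-exo-tet mode. The single stereocentre is catalyst-controlled: the ketone enantiomer fixes the (S)-epoxide, and stereospecific inversion at the attacked carbon turns it into the (R)-aryl ether of the target. Chemoselectivity between the two alkenes is needed and should come from the higher nucleophilicity and lower shielding of the prenyl group compared with the trans-disubstituted 6-alkenyl group, which sits between the 5-acetoxy/7-methoxy-substituted ring A and an isopropyl group, with KHSO5 as the limiting reagent. Regioselectivity (secondary carbon and seven-membered ring rather than tertiary carbon and eight-membered ring) follows from the SN2 character under basic conditions, and only the 2'-oxygen can reach the epoxide, since the 4'-oxygen is para to the biaryl bond and the 5-oxygen lies across the C4 carbonyl.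

**Compound list**
1 | 2-bromo-1,3-dimethoxybenzene | COc1cccc(OC)c1Br | starting material
2 | 2-(4-bromo-3,5-dimethoxyphenyl)-4,4,5,5-tetramethyl-1,3,2-dioxaborolane | COc1cc(B2OC(C)(C)C(C)(C)O2)cc(OC)c1Br | intermediate (not isolated)
3 | 4-bromo-3,5-dimethoxyphenol | COc1cc(O)cc(OC)c1Br | intermediate
4 | 1-(3-bromo-6-hydroxy-2,4-dimethoxyphenyl)ethan-1-one | CC(=O)c1c(O)cc(OC)c(Br)c1OC | intermediate
5 | methyl 2,4-dihydroxybenzoate | COC(=O)c1ccc(O)cc1O | starting material
6 | methyl 2,4-bis(methoxymethoxy)benzoate | COCOc1ccc(C(=O)OC)c(OCOC)c1 | intermediate (not isolated)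
7 | 2,4-bis(methoxymethoxy)benzoic acid | COCOc1ccc(C(=O)O)c(OCOC)c1 | intermediate
8 | 2-acetyl-4-bromo-3,5-dimethoxyphenyl 2,4-bis(methoxymethoxy)benzoate | CC(=O)c1c(OC(=O)c2ccc(OCOC)cc2OCOC)cc(OC)c(Br)c1OC | intermediate
9 | 1-(3-bromo-6-hydroxy-2,4-dimethoxyphenyl)-3-[2,4-bis(methoxymethoxy)phenyl]propane-1,3-dione | COCOc1ccc(C(=O)CC(=O)c2c(O)cc(OC)c(Br)c2OC)c(OCOC)c1 | intermediate
10 | 1-bromo-3-methylbut-2-ene (prenyl bromide) | CC(C)=CCBr | starting material
11 | 1-(3-bromo-6-hydroxy-2,4-dimethoxyphenyl)-3-[2,4-bis(methoxymethoxy)phenyl]-2-(3-methylbut-2-en-1-yl)propane-1,3-dione, racemic | COCOc1ccc(C(=O)C(CC=C(C)C)C(=O)c2c(O)cc(OC)c(Br)c2OC)c(OCOC)c1 | intermediate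
12 | 6-bromo-2-[2,4-bis(methoxymethoxy)phenyl]-5,7-dimethoxy-3-(3-methylbut-2-en-1-yl)-4H-chromen-4-one | COCOc1ccc(-c2oc3cc(OC)c(Br)c(OC)c3c(=O)c2CC=C(C)C)c(OCOC)c1 | intermediate (not isolated)
13 | 6-bromo-2-(2,4-dihydroxyphenyl)-5,7-dimethoxy-3-(3-methylbut-2-en-1-yl)-4H-chromen-4-one | COc1cc2oc(-c3ccc(O)cc3O)c(CC=C(C)C)c(=O)c2c(OC)c1Br | intermediate
14 | 6-bromo-2-(2,4-dihydroxyphenyl)-5-hydroxy-7-methoxy-3-(3-methylbut-2-en-1-yl)-4H-chromen-4-one | COc1cc2oc(-c3ccc(O)cc3O)c(CC=C(C)C)c(=O)c2c(O)c1Br | intermediate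
15 | 3-methylbut-1-yne | CC(C)C#C | starting material
16 | pinacolborane (4,4,5,5-tetramethyl-1,3,2-dioxaborolane) | B1OC(C)(C)C(C)(C)O1 | starting material
17 | (E)-4,4,5,5-tetramethyl-2-(3-methylbut-1-en-1-yl)-1,3,2-dioxaborolane | CC(C)/C=C/B1OC(C)(C)C(C)(C)O1 | intermediate
18 | artocarpin, 2-(2,4-dihydroxyphenyl)-5-hydroxy-7-methoxy-6-[(E)-3-methylbut-1-en-1-yl]-3-(3-methylbut-2-en-1-yl)-4H-chromen-4-one | COc1cc2oc(-c3ccc(O)cc3O)c(CC=C(C)C)c(=O)c2c(O)c1/C=C/C(C)C | intermediate
19 | artocarpin 5,2',4'-triacetate | COc1cc2oc(-c3ccc(OC(C)=O)cc3OC(C)=O)c(CC=C(C)C)c(=O)c2c(OC(C)=O)c1/C=C/C(C)C | intermediate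
20 | 2-[2,4-bis(acetyloxy)phenyl]-3-{[(2S)-3,3-dimethyloxiran-2-yl]methyl}-7-methoxy-6-[(E)-3-methylbut-1-en-1-yl]-4-oxo-4H-chromen-5-yl acetate | COc1cc2oc(-c3ccc(OC(C)=O)cc3OC(C)=O)c(C[C@@H]4OC4(C)C)c(=O)c2c(OC(C)=O)c1/C=C/C(C)C | intermediate (not isolated)
21 | target CNP0216454.1: flavone with ring D (2'-O–CH[C(CH3)2OH]–CH2–C3, R at CH), 5-OH, 4'-OH, 7-OMe, 6-[(E)-3-methylbut-1-enyl] | COc1cc2oc3c(c(=O)c2c(O)c1/C=C/C(C)C)C[C@H](C(C)(C)O)Oc1cc(O)ccc1-3 | target

**Count and risks**
Total step count: 12. Longest linear sequence: 10 steps (steps 1, 2, 4, 5, 6, 7, 8, 10, 11, 12).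

Steps most likely to fail:

1. Step 12. The risk is loss of chemoselectivity: the 6-alkenyl group may be epoxidised in competition with the prenyl group, or acetates may be lost early so that phenoxides meet the oxidant. Fallback: reorder so that only one alkene is present at the oxidation. Setting out from 14, acetylation (Ac2O, pyridine, DMAP) should give 6-bromo-2-[2,4-bis(acetyloxy)phenyl]-7-methoxy-3-(3-methylbut-2-en-1-yl)-4-oxo-4H-chromen-5-yl acetate F1. The same one-pot sequence (L-fructose-derived Shi ketone, Oxone, pH ≈ 10, 0 °C; then K2CO3, MeOH) should pass through the (S)-epoxide triacetate F2 to the 6-bromo oxepinoflavone F3; the aryl bromide is inert to the oxidant. Suzuki–Miyaura coupling of F3 with 17 (Pd(OAc)2, SPhos, K3PO4, 1,4-dioxane–H2O) then returns to the route at 21.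

2. Step 10. The risk is slow oxidative addition into the hindered aryl bromide once the phenols are deprotonated, with protodebromination and protodeboronation taking over. Fallback: a base-free Stille coupling, in which the phenols stay neutral. Setting out from 14, coupling with (E)-tributyl(3-methylbut-1-en-1-yl)stannane F4 (from 15 and Bu3SnH with PdCl2(PPh3)2, the β-(E) isomer being separated) under Pd2(dba)3/P(t-Bu)3 in NMP at 90 °C should give artocarpin and return to the route at 18.

3. Step 6. The risk is O-alkylation of the phenol or enol oxygen, or sluggish alkylation at the hindered central carbon. Fallback: form the C–C bond at the methyl ketone stage. Setting out from 4, the dianion (LiN(SiMe3)2, 2.2 equiv, THF, −78 °C) should be alkylated by 10 at carbon to give 1-(3-bromo-6-hydroxy-2,4-dimethoxyphenyl)-5-methylhex-4-en-1-one F5. Steglich esterification with 7 should give 4-bromo-3,5-dimethoxy-2-(5-methylhex-4-enoyl)phenyl 2,4-bis(methoxymethoxy)benzoate F6, and Baker–Venkataraman rearrangement of F6 (KOH, pyridine, 50 °C) returns to the route at 11.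

Further compounds
F1 | step 12 | 6-bromo-2-[2,4-bis(acetyloxy)phenyl]-7-methoxy-3-(3-methylbut-2-en-1-yl)-4-oxo-4H-chromen-5-yl acetate | COc1cc2oc(-c3ccc(OC(C)=O)cc3OC(C)=O)c(CC=C(C)C)c(=O)c2c(OC(C)=O)c1Br
F2 | step 12 | 6-bromo-2-[2,4-bis(acetyloxy)phenyl]-3-{[(2S)-3,3-dimethyloxiran-2-yl]methyl}-7-methoxy-4-oxo-4H-chromen-5-yl acetate | COc1cc2oc(-c3ccc(OC(C)=O)cc3OC(C)=O)c(C[C@@H]4OC4(C)C)c(=O)c2c(OC(C)=O)c1Br
F3 | step 12 | 6-bromo analogue of the target (ring D closed, R at CH, 5-OH, 4'-OH, 7-OMe) | COc1cc2oc3c(c(=O)c2c(O)c1Br)C[C@H](C(C)(C)O)Oc1cc(O)ccc1-3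
F4 | step 10 | (E)-tributyl(3-methylbut-1-en-1-yl)stannane | CCCC[Sn](CCCC)(CCCC)/C=C/C(C)C
F5 | step 6 | 1-(3-bromo-6-hydroxy-2,4-dimethoxyphenyl)-5-methylhex-4-en-1-one | CC(C)=CCCC(=O)c1c(O)cc(OC)c(Br)c1OC
F6 | step 6 | 4-bromo-3,5-dimethoxy-2-(5-methylhex-4-enoyl)phenyl 2,4-bis(methoxymethoxy)benzoate | CC(C)=CCCC(=O)c1c(OC(=O)c2ccc(OCOC)cc2OCOC)cc(OC)c(Br)c1OC
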